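The rate constants are those of an exercise, and the outcome is calculated.

The nucleophile is the molecule to follow: we take one and ask what can become of it, in flasks that differ in its charge.

the same everywhere: electrophile 0.10 M; gas 45 mM (held); time 5.0 h
- south-east: nucleophile 0.120 M
- north-west: nucleophile 0.480 M
- south: nucleophile 0.240 M

    electrophile + nucleophile → acid set free + target (k1 = 3.3 /M/h)
    nucleophile + acid set free ⇌ protonated nucleophile, settled at all times (K2 = 18000 /M)
    acid set free + free base ⇌ salt of the base, settled at all times (K3 = 330 /M)
    2 nucleophile → self-condensation product (k4 = 3.0 /M/h)
    gas ⇌ free base, rate k5*(csat - [free base]) (k5 = 1.5 /h, csat = 45 mM)

- for a step with 2 of a species take k times the square, and two of it per event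
- at the start none of free base is dissolved
- run time (south-east): 5.0 h

- part of the electrophile that has reacted at the end, south-east
- part of the electrophile that has reacted at the end, north-west
- part of the electrophile that has reacted at the end, south
- what raising the concentration of nucleophile from its lowest to its highest value here does to the part of the electrophile that has reacted (changes below 5 percentage points count as none) (it rises / no change / it falls)

Which numbers must we know well? The constant for acid on nucleophile need not be exact. Times [nucleophile] it starts at 2200 in south-east, so each acid set free parks a second nucleophile. The base competes with 14.8 against that figure, so we drop its constant and its transfer for now, though they may count late, once free nucleophile is very low. The two rate constants matter, but for the stopping point through their ratio. Taking the self-condensation constant at twice its value moves the south-east stop of the rule below by 8.4 percentage points.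

Now the number. The fork number g = 1.82, also a selectivity factor, times [nucleophile]/[electrophile], is nucleophile taken by self-condensation over nucleophile taken by coupling. Each electrophile used thus costs free nucleophile two plus that ratio. Integrating with p = 1.22 and h = 2.44, and with the base left out, the share of electrophile left where free nucleophile reaches zero is (h[electrophile]/([nucleophile] + h[electrophile])) to the power p, both as charged. Nucleophile's first half-life by self-condensation in south-east, 1.39 h, is shorter than the run, so as our estimate for the end of the run we commit to the stops: 38.6 % in south-east, 56.7 % in south, and an estimate below 73.5 % in north-west. The trend: it rises.

The forecast gives 35 % in south-east, 51 % in south and 66 % in north-west, and it rises, holding that “each coupling costs two free nucleophile”. Its north-west figure is lower than our estimate there.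

The flasks give 37.1 % in south-east, 53.1 % in south and 67.9 % in north-west, and it rises by 31 points, so the forecast holds; for it to go wrong in south-east the flask has to move, and at 0.150 M of nucleophile the south-east answer has moved 5 points upward, away from the forecast's 35 %. In south, g times the charged ratio is the 4.4 read just after the start, and at 0.306 h self-condensation still took 3.1 times as much nucleophile as coupling. At the end south holds, unbound, 4.5 % of its nucleophile against 47 % of its electrophile.

South with 0.060 M of electrophile keeps g, and the rule puts its stop at 69.4 %. The computed flask reads 59.4 %, below that, with 7.0 % of its nucleophile still unbound.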